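The runs come from a simulation with made-up constants, noise included.

What goes astray in these flasks, and how much Xp does the summer run hold at 27 h?

| flask | Xa | Xb | time |
|---|---|---|---|
| midnight | 250 mM | 250 mM |  |
| dusk | 500 mM | 250 mM |  |
| winter | 250 mM | 120 mM |  |
| summer | 120 mM | 120 mM | 27 h |

| run | time / h | [Xp] / mM |
|---|---|---|
| midnight run | 3.4 | 19.4 |
| midnight run | 6.8 | 39.0 |
| midnight run | 10 | 51.4 |
| midnight run | 14 | 61.4 |
| midnight run | 17 | 65.6 |
| midnight run | 20 | 68.2 |
| midnight run | 24 | 72.0 |
| midnight run | 27 | 72.2 |
| dusk run | 3.4 | 32.1 |
| dusk run | 6.8 | 64.0 |
| dusk run | 10 | 80.8 |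
| dusk run | 14 | 94.1 |
| dusk run | 17 | 101.2 |
| dusk run | 20 | 103.3 |
| dusk run | 24 | 105.9 |
| dusk run | 27 | 107.1 |
| winter run | 3.4 | 12.6 |
| winter run | 6.8 | 26.8 |
| winter run | 10 | 36.2 |
| winter run | 14 | 45.0 |
| winter run | 17 | 47.9 |
| winter run | 20 | 50.1 |
| winter run | 24 | 52.4 |
| winter run | 27 | 52.3 |

(scatter of a reading: 0.8 mM)

- Overall: Xa + Xb -> Xp.
- Constant volume, constant temperature.
- "The second partner" is Xb.
- An order is taken over about fifteen percent of the charge, up and down.

- reaction order in [Xa] at the outset, round the charge of the midnight run, defined at two percent of the Xa turned into Xp (one fixed amount of Xp, the same in the runs compared)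
- reaction order in [Xb] at the outset, round the charge of the midnight run, defined at two percent of the Xa turned into Xp
- Xp in the summer run at 27 h, as a share of the Xa charged
- which of these the readings show (the substrate pairs with itself / two substrates go astray together / the second partner is lost by itself / the second partner is lost in pairs)

Between 24 h and 27 h the midnight run moves from 72.0 mM to 72.2 mM and the dusk run from 105.9 mM to 107.1 mM; the summer run is asked at 27 h, so I take the reading at that time in each run as its end amount. The end exponent, the powers of ten of end Xp gained per power of ten of one charge with the other held, is 0.569 for Xa, from midnight to dusk, and 0.439 for Xb, from winter to midnight.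

A first-order loss takes the same share of Xb at any charge, so while Xa stays near its charge it gives an exponent near 1. A loss in pairs takes a bigger share of a bigger charge, so it gives less. My reading of 0.439 is lower than 1, so I commit to Xb lost in pairs, though these exponents do not clear a loss of Xa.

From winter to summer, the Xb charge stays at 120 mM and the Xa charge drops by 0.319 of a power of ten. I carry the exponent for Xa over from the midnight and dusk runs to this lower range, so my estimate of end Xp drops by 0.182 of a power, to 34.4 mM, which is 28.7% of the summer charge of Xa.

The forecast gives orders of 0.75 in Xa and 0.5 in Xb, 24.5% for the summer run, and "the second partner is lost by itself", holding that “the loss clock is concentration-independent”. It parts from me on the loss, and its share stands below mine.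

The flask gives orders of 0.71 and 0.40, 28.1% for the summer run, and "the second partner is lost in pairs".

    Xa + Xb → Xi (1.469 /M/h)
    Xi → Xp (0.1523 /h)
    2 Xb → Z (4.500 /M/h)

Taken from that result, the end exponent for Xa from winter to summer is 0.596, beside 0.569 from midnight to dusk. At the start the pair step takes Xb 6.13 times as fast as the step to Xi in the midnight run and 2.94 times as fast in the winter run, and the first half-life of Xb by pairing alone is 0.444 h at the midnight charge. The intermediate Xi, with a mean life of 6.57 h, longer than that half-life, turns into Xp meanwhile and after, and the midnight run reads 72.2 mM at 27 h.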